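**Assumption:** emmaosunin has no stereocentre, so every sp3 intermediate is carried as a racemate or diastereomer mixture and its SMILES is written without stereodescriptors. Pyranone intermediates are numbered O1, C2 (aryl), C3 (OMe), C4 (C=O), C5, C6; the target uses chromone numbering.

## The problem

Emmaosunin 16 is a fully substituted flavonol ether: a 4H-chromen-4-one whose pyranone ring C carries a 3-methoxyphenyl group at C2 and a methoxyl at C3 and is fused through C4a–C8a to a benzene ring A that bears no hydrogen. There is no stereocentre, so nothing has to be controlled in three dimensions and no centre can direct another; the whole difficulty is the substitution pattern of ring A. C5, C6, C7 and C8 each carry oxygen, three as methyl ethers and one, at C5, as a free phenol hydrogen-bonded to the C4 carbonyl. Building ring C onto a ready-made pentaoxygenated benzene needs a hexasubstituted arene and then a selective O-demethylation at C5 beside four other aryl methyl ethers and the C3 enol ether, and hard Lewis acids do not discriminate well among these. Ring A is also a hydroquinone monoether (C5 OH para to C8 OMe) that is easily oxidised to the 5,8-quinone, and the γ-pyranone is opened by hard nucleophiles at C2, so late oxidants and strong nucleophilic bases are to be avoided. The enabling feature is that ring A (C4a, C5, C6, C7, C8, C8a) consists of four oxygenated carbons, C5 to C8, joined to a C4a=C8a unit. The four carbons map onto a squaric ester, the para pair C5-OH/C8-OMe is what a ring-expanding 4-alkoxy-4-alkenylcyclobutenone delivers from its ketene oxygen and its carbinol ether, and C4a=C8a is the C5=C6 bond of a monocyclic 4-pyranone that already holds C2, C3 and C4 with their substituents.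

## Retrosynthesis

**16 ⇒ 13.** The C4a–C5 bond is cut, and formally the σ bond of a cyclobutenone is restored. Backwards, phenol 16 is the enol of the 4aH-dienone 15, which is the 6π-closure product of the (Z)-dienylketene 14, which is the ring-opened form of 2,3,4-trimethoxy-4-(pyranonyl)cyclobutenone 13. The neighbouring cuts through ring C (O1–C8a, C4a–C4, O1–C2) all leave a pentaoxygenated benzene to be made and later demethylated. This cut removes the benzene ring altogether and delivers the C5 oxygen as the free phenol. Precursor 13 is an isomer of the target with one monocyclic pyranone, one four-membered ring and a single racemic stereocentre. The forward reaction needs outward rotation of the methoxyl on the sp3 carbon in the ring opening and closure of the ketene onto pyranone C5.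

**13 ⇒ 9 + 10.** The bond between pyranone C6 and the quaternary cyclobutenone carbon (the future C8–C8a bond) is cut, together with the O–CH3 bond of the tertiary ether. Dimethyl squarate 10 has two equivalent carbonyl groups, so addition of the pyranonyllithium 11 raises no regiochemical question. Methylation of the lithium alkoxide 12 in the same flask fixes the C8 methoxyl. Joining the two rings by a cross-coupling at the same bond was considered as the neighbouring cut, but it would give a ring A without oxygen at C8. The precursor 3-methoxy-2-(3-methoxyphenyl)-4H-pyran-4-one 9 has a single C–H next to the ring oxygen, so the forward step needs site-selective deprotonation at C6 without attack on the pyranone.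

**9 ⇒ 8.** The O–CH3 bond at C3 is cut. Methylation comes before the metalation because the free enolic hydroxyl of 8 would consume base and deactivate the ring. The methyl group is also the C3 methoxyl of the target, so it is not a protecting group.

**8 ⇒ 7 ⇒ 6.** A 3-hydroxy-4-pyranone stands one oxidation level above the pyranone that a furan ring expansion gives (two hydrogens fewer), so a ring expansion alone cannot reach 8. One oxygen has to be added at C4 and the anomeric substituent lost. Backwards, 8 comes from epoxy ketone 7 by acid-induced isomerisation and loss of methanol, and 7 from enone 6 by epoxidation of C4=C5. Nucleophilic peroxide is preferred over electrophilic halogenation of the enone because a halogen could also attack the anisole ring. The epoxidation requires the anomeric carbon to be a base-stable acetal, so 6 is the 6-methoxy compound.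

**6 ⇒ 4 (through 5).** The O1–C6 acetal bond and the C3 carbonyl are traced back to a furan. Oxidative 1,4-dimethoxylation of furyl carbinol 4 gives dihydrofuran 5, and acid-catalysed acetal exchange gives pyranone 6. Four of the five ring carbons of the pyranone come from the furan ring of 4, the fifth from its carbinol carbon and the ring oxygen from its hydroxyl, and the aryl group is already attached.

**4 ⇒ 1 + 2 (through 3).** The aryl–carbinol C–C bond is cut. 3-Bromoanisole 1 is converted into Grignard reagent 3, which adds to furfural 2. Both are commodity chemicals and the reaction has no selectivity issue.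

## Roads not taken

**Alternative 1:** The cut runs through ring C at O1–C8a, C4a–C4 and O1–C2. It leads back to 3,4,5,6-tetramethoxybenzyne A4 and 3-(3-methoxyphenyl)prop-2-ynoic acid A3. Aryne A4 would be released by fluoride from 3,4,5,6-tetramethoxy-2-(trimethylsilyl)phenyl triflate A2.
- Forward key step: the carboxylate of A3 adds to A4, the resulting aryl anion attacks its own ester carbonyl (acyl shift from O to C), and the phenoxide adds to the ynone to give 5,6,7,8-tetramethoxy-2-(3-methoxyphenyl)chromen-4-one A1.
- Merits: A4 is symmetric, so there is no regiochemistry; three bonds and ring C form in one operation; no pericyclic step and no pyranone anion are needed. In convergence this road is better than the chosen plan.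
- Weak points: A1 has hydrogen at C3 and a methyl ether at C5, so it still needs C3 oxygenation, methylation and a Lewis-acid demethylation that must pick C5 out of six methyl ethers. A2 is a hexasubstituted benzene that needs its own multistep preparation. The acyl shift has to beat protonation of a hindered, electron-rich aryl anion.
- Comparison: the chosen plan is less convergent, but its key step ends at 16 with every oxygen in final form, and its ring A carbons come from commercial 10.

**Alternative 2:** The cut removes C7–C8, C5–C6 and C4a–C5. Ring A is assembled from the pentacarbonylchromium methoxy(pyranonyl)carbene complex A6 (zerovalent chromium), 1,2-bis(pinacolatoboryl)ethyne A7 and one carbonyl ligand.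
- Forward key step: a Dötz benzannulation of A6 with A7 gives 5-hydroxy-3,8-dimethoxy-2-(3-methoxyphenyl)-6,7-bis(pinacolatoboryl)chromen-4-one A5.
- Merits: like the product of the chosen key step, A5 has C5 as a free phenol para to a C8 methoxyl, and its two boron groups would allow analogues at C6 and C7. In that flexibility it is superior.
- Weak points: A6 has to be made from the same lithiated pyranone 11, so it shares the least secure operation of the chosen plan and adds stoichiometric Cr(CO)6. Alkyne A7 is bulky and its C–B bonds are prone to protodeboronation, and alkenyl-type carbenes often divert to cyclobutenones or furans. The phenol of A5 leaves the reaction bound to chromium and needs oxidative decomplexation, which endangers a hydroquinone monoether. The two C–B bonds of A5 must then be oxidised to C–O and the two new hydroxyls methylated selectively against the C5 phenol.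
- Comparison: in the chosen plan squarate 10 acts as a pre-oxygenated alkyne plus carbon monoxide without any metal, and nothing is left to do after the ring closes.

**Alternative 3:** The only cut is O1–C8a. The precursor is 2-methoxy-1-(3-methoxyphenyl)-3-(2,3,4,5-tetramethoxyphenyl)propane-1,3-dione A9.
- Forward key step: anodic oxidation of the tetramethoxyphenyl ring of A9 lets the enol oxygen attack the single aryl C–H carbon to give 3,5,6,7,8-pentamethoxy-2-(3-methoxyphenyl)chromen-4-one A8.
- Merits: A9 comes from classical ester–ketone condensation at ordinary temperature, only one aryl C–H exists so the site of closure is fixed, and no chemical oxidant is needed. Its early steps are more robust and more scalable than the low-temperature metalation of 9, and in that respect it is the better plan.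
- Weak points: the radical cation formed from A9 has most spin density on methoxyl-bearing carbons, so ipso attack and loss of methanol compete with C–H substitution. The 2-methoxy-1,3-diketone unit of A9 is little enolised. A8 is itself oxidisable. The route again ends with a selective demethylation at C5, and the tetramethoxyphenyl half of A9 has to be built from a tetraoxygenated benzene.
- Comparison: the chosen plan delivers the C5 phenol directly, uses no late deprotection and takes ring A from a commercial four-carbon unit.

Key step: step 7

## Route

Step 1
Reactants: 1 3-bromoanisole; 2 furfural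
Product: 4 (furan-2-yl)(3-methoxyphenyl)methanol (racemic), via 3-methoxyphenylmagnesium bromide 3 (not isolated)
Conditions: Mg, I2 (cat.), THF, reflux; then 2, THF, 0 °C to rt; sat. aq. NH4Cl
Reagents that add atoms: none
Why: Grignard formation and addition to a non-enolisable aldehyde; the carbinol centre forms racemic, which is immaterial because it later becomes sp2 C2 of the pyranone.

Step 2
Reactants: 4 (furan-2-yl)(3-methoxyphenyl)methanol
Product: 6 6-methoxy-2-(3-methoxyphenyl)-2H-pyran-3(6H)-one (cis/trans mixture, racemic), via dimethoxydihydrofuran carbinol 5 (not isolated)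
Conditions: Br2 (1.0 equiv), Na2CO3, MeOH, −40 °C; filter, concentrate; then HCO2H, MeOH, rt
Reagents that add atoms: methanol, CO
Why: Clauson-Kaas 1,4-dimethoxylation of the furan followed by acid-catalysed acetal exchange (Achmatowicz rearrangement in its methanolic form), in which the ring oxygen leaves the acetal carbon, the carbinol oxygen recloses on the oxocarbenium ion and the hemiketal collapses to the ketone; one equivalent of bromine at −40 °C should be consumed by the furan far faster than by the anisole ring, and the two new stereocentres are uncontrolled and later removed.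

Step 3
Reactants: 6 6-methoxy-2-(3-methoxyphenyl)-2H-pyran-3(6H)-one
Product: 7 2-methoxy-4-(3-methoxyphenyl)-3,7-dioxabicyclo[4.1.0]heptan-5-one (the 4,5-epoxide of 6; diastereomer mixture, racemic)
Conditions: 30% aq. H2O2, NaOH (cat.), MeOH, 0 °C
Reagents that add atoms: hydrogen peroxide, OO
Why: Weitz–Scheffer nucleophilic epoxidation of the enone; the anomeric carbon is a base-stable acetal and the anisole ring is inert to a nucleophilic oxidant; attack anti to the C6 methoxyl is expected but the configuration is irrelevant because all four stereocentres are lost in step 4.

Step 4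
Reactants: 7 2-methoxy-4-(3-methoxyphenyl)-3,7-dioxabicyclo[4.1.0]heptan-5-one
Product: 8 3-hydroxy-2-(3-methoxyphenyl)-4H-pyran-4-one
Conditions: 2 M aq. H2SO4, 1,4-dioxane, 90 °C
Reagents that add atoms: none
Why: Acid-catalysed isomerisation of the α,β-epoxy ketone to the diosphenol, tautomerisation to the C2=C3 enol and β-elimination of methanol across C5–C6, the established way from 6-alkoxy-4,5-epoxypyran-3-ones to 3-hydroxy-4-pyranones; formation of the conjugated γ-pyranone drives it and the aryl methyl ether survives dilute aqueous acid.

Step 5
Reactants: 8 3-hydroxy-2-(3-methoxyphenyl)-4H-pyran-4-one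
Product: 9 3-methoxy-2-(3-methoxyphenyl)-4H-pyran-4-one
Conditions: MeI, K2CO3, acetone, reflux
Reagents that add atoms: iodomethane, CI
Why: Williamson O-methylation of the acidic enolic hydroxyl of a 3-hydroxy-4-pyranone, routine for this class; no other nucleophilic site is present.

Step 6
Reactants: 9 3-methoxy-2-(3-methoxyphenyl)-4H-pyran-4-one; 10 dimethyl squarate
Product: 13 2,3,4-trimethoxy-4-[5-methoxy-6-(3-methoxyphenyl)-4-oxo-4H-pyran-2-yl]cyclobut-2-en-1-one (racemic), via 6-lithiopyranone 11 (not isolated), via lithium cyclobutenolate 12 (not isolated)
Conditions: LiTMP, THF, −78 °C; then 10, THF, −78 °C; then MeOTf (1.1 equiv), −78 to −20 °C; aq. NaHCO3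
Reagents that add atoms: methyl trifluoromethanesulfonate, COS(=O)(=O)C(F)(F)F
Why: Deprotonative lithiation of a γ-pyranone at its oxygen-adjacent vinylic C–H with the hindered amide LiTMP (the site known for chromones), 1,2-addition of the vinyllithium to one of the two equivalent carbonyls of the squarate ester, and O-methylation of the tertiary lithium alkoxide by methyl triflate; C2 is blocked by the aryl group so C6 is the only oxygen-adjacent C–H, the bulky base should not add to the pyranone, and the new quaternary centre forms racemic.

Step 7
Reactants: 13 2,3,4-trimethoxy-4-[5-methoxy-6-(3-methoxyphenyl)-4-oxo-4H-pyran-2-yl]cyclobut-2-en-1-one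
Product: 16 emmaosunin (5-hydroxy-3,6,7,8-tetramethoxy-2-(3-methoxyphenyl)-4H-chromen-4-one), via (Z)-dienylketene 14 (not isolated), via 4aH-chromene-4,5-dione tautomer 15 (not isolated)
Conditions: degassed toluene, 110 °C, Ar
Reagents that add atoms: none
Why: This is a Moore rearrangement, and the closest known class is the 4-aryl-, 4-heteroaryl- and 4-alkenyl-4-alkoxycyclobutenones made from squarate esters, which give hydroquinone monoethers. On heating, the bond between the carbonyl carbon and the sp3 carbon of 13 opens in a thermal conrotatory 4π electrocyclic reaction to the dienylketene 14. Ring A then closes by a thermal disrotatory 6π electrocyclisation that involves the ketene C=C, the central C=C and the pyranone C5=C6 bond; the electrophilic ketene carbon bonds to the nucleophilic α-carbon of the vinylogous ester (the C4a–C5 bond) and gives the six-membered dienone 15. The C4a hydrogen of 15 lies between two carbonyl groups and should enolise at once, so the ketene oxygen ends as the chelated C5 phenol and aromatisation of ring A makes the sequence irreversible. No stereocentre is created: the quaternary carbon of 13 becomes sp2 C8 and the transient C4a centre of 15 is lost on tautomerisation. The selectivity needed is torquoselectivity, because only the (Z)-ketene with the pyranonyl group turned inward can cyclise; the methoxyl on the sp3 carbon is the stronger lone-pair donor and rotates outward, which leaves the unsaturated pyranonyl group in the inward position. Closure has no regiochemical alternative because the other neighbour of pyranone C6 is the ring oxygen, and the four oxygens arrive differentiated (C6 and C7 methoxyls from the squarate enol ethers, C8 methoxyl from the carbinol ether, C5 hydroxyl from the ketene).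

## Compound list

1 | 3-bromoanisole | COc1cccc(Br)c1 | starting material
2 | furfural | O=Cc1ccco1 | starting material
3 | 3-methoxyphenylmagnesium bromide | COc1cccc([Mg]Br)c1 | intermediate
4 | (furan-2-yl)(3-methoxyphenyl)methanol (racemic) | COc1cccc(c1)C(O)c1ccco1 | intermediate
5 | (2,5-dimethoxy-2,5-dihydrofuran-2-yl)(3-methoxyphenyl)methanol (diastereomer mixture) | COc1cccc(c1)C(O)C1(OC)C=CC(OC)O1 | intermediate
6 | 6-methoxy-2-(3-methoxyphenyl)-2H-pyran-3(6H)-one (cis/trans mixture, racemic) | COC1C=CC(=O)C(O1)c1cccc(OC)c1 | intermediate
7 | 2-methoxy-4-(3-methoxyphenyl)-3,7-dioxabicyclo[4.1.0]heptan-5-one (diastereomer mixture, racemic) | COC1OC(c2cccc(OC)c2)C(=O)C2OC12 | intermediate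
8 | 3-hydroxy-2-(3-methoxyphenyl)-4H-pyran-4-one | COc1cccc(c1)-c1occc(=O)c1O | intermediate
9 | 3-methoxy-2-(3-methoxyphenyl)-4H-pyran-4-one | COc1cccc(c1)-c1occc(=O)c1OC | intermediate
10 | dimethyl squarate (3,4-dimethoxycyclobut-3-ene-1,2-dione) | COC1=C(OC)C(=O)C1=O | starting material
11 | [5-methoxy-6-(3-methoxyphenyl)-4-oxo-4H-pyran-2-yl]lithium | COc1cccc(c1)-c1oc([Li])cc(=O)c1OC | intermediate
12 | lithium 2,3-dimethoxy-1-[5-methoxy-6-(3-methoxyphenyl)-4-oxo-4H-pyran-2-yl]-4-oxocyclobut-2-en-1-olate (racemic) | COc1cccc(c1)-c1oc(cc(=O)c1OC)C1(O[Li])C(OC)=C(OC)C1=O | intermediate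
13 | 2,3,4-trimethoxy-4-[5-methoxy-6-(3-methoxyphenyl)-4-oxo-4H-pyran-2-yl]cyclobut-2-en-1-one (racemic) | COc1cccc(c1)-c1oc(cc(=O)c1OC)C1(OC)C(OC)=C(OC)C1=O | intermediate
14 | (3Z)-2,3,4-trimethoxy-4-[5-methoxy-6-(3-methoxyphenyl)-4-oxo-4H-pyran-2-yl]buta-1,3-dien-1-one | O=C=C(OC)/C(OC)=C(/OC)c1cc(=O)c(OC)c(o1)-c1cccc(OC)c1 | intermediate
15 | 3,6,7,8-tetramethoxy-2-(3-methoxyphenyl)-4aH-chromene-4,5-dione (racemic) | COC1=C(OC)C(OC)=C2OC(=C(OC)C(=O)C2C1=O)c1cccc(OC)c1 | intermediate
16 | emmaosunin, 5-hydroxy-3,6,7,8-tetramethoxy-2-(3-methoxyphenyl)-4H-chromen-4-one | COc1cccc(-c2oc3c(OC)c(OC)c(OC)c(O)c3c(=O)c2OC)c1 | target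

## Step count and least certain steps

Total step count: 7. Longest linear sequence: 7 steps (1 and 2 to 16); dimethyl squarate 10 enters at step 6.

**Step 7 (key step).** The 6π closure onto the cross-conjugated pyranone double bond may be slow compared with diversion of the ketene (dimerisation, capture by traces of nucleophile). Partial inward rotation of the methoxyl would give a ketene that cannot close and decays. Moving to p-xylene at reflux is the first adjustment. The fallback changes what is asked of the ring expansion: it uses the free carbinol, whose hydroxyl has the strongest outward preference, and sets the C8 ether afterwards. It sets out from alkoxide 12, which is quenched with aqueous NH4Cl instead of methyl triflate to give 4-hydroxy-2,3-dimethoxy-4-[5-methoxy-6-(3-methoxyphenyl)-4-oxo-4H-pyran-2-yl]cyclobut-2-en-1-one F1, the classical free-carbinol substrate of this rearrangement. Thermolysis under argon should give the hydroquinone 5,8-dihydroxy-3,6,7-trimethoxy-2-(3-methoxyphenyl)-4H-chromen-4-one F2. Monomethylation with one equivalent of MeI and K2CO3 in acetone under argon should take place at the C8 hydroxyl, because the C5 hydroxyl is tied up in the hydrogen bond to the C4 carbonyl. The route is rejoined at 16.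

**Step 6.** Three processes threaten this step: self-condensation or ring opening of the lithiated pyranone before it meets the squarate, deprotonation at C5 directed by lithium on the carbonyl oxygen, and O-methylation of the pyranone carbonyl (pyrylium formation) or incomplete methylation of the hindered alkoxide. The fallback separates the three events and avoids a lithium amide. It sets out from 9, which is zincated at C6 with TMPZnCl·LiCl in THF at rt to [5-methoxy-6-(3-methoxyphenyl)-4-oxo-4H-pyran-2-yl]zinc chloride F3, and iodine converts this into 6-iodo-3-methoxy-2-(3-methoxyphenyl)-4H-pyran-4-one F4. Iodine–magnesium exchange with i-PrMgCl·LiCl at −40 °C gives [5-methoxy-6-(3-methoxyphenyl)-4-oxo-4H-pyran-2-yl]magnesium chloride F5, free of amine. This adds to 10 and, after aqueous NH4Cl, gives the carbinol 4-hydroxy-2,3-dimethoxy-4-[5-methoxy-6-(3-methoxyphenyl)-4-oxo-4H-pyran-2-yl]cyclobut-2-en-1-one F1, which is isolated. Methylation with MeI, Ag2O and K2CO3 in acetonitrile, conditions that do not alkylate a pyranone carbonyl, rejoins the route at 13.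

**Step 3.** The C2 hydrogen of 6 is benzylic and α to the ketone. Base-induced enolisation with expulsion of the anomeric methoxide, or ring opening, may compete with peroxide addition. The fallback puts the C4 heteroatom in at the furan stage and uses neither base nor peroxide. It sets out from Grignard reagent 3, which is added to commercial 3-bromofuran-2-carbaldehyde (O=Cc1occc1Br) to give (3-bromofuran-2-yl)(3-methoxyphenyl)methanol F6. Achmatowicz rearrangement with NBS and NaHCO3 in THF/H2O at 0 °C should give 4-bromo-6-hydroxy-2-(3-methoxyphenyl)-2H-pyran-3(6H)-one F7. Heating F7 in aqueous H2SO4/dioxane should dehydrate it to the 4-bromo-3-hydroxypyrylium ion, which water attacks at C4 with loss of HBr (the halopyranone hydrolysis used for maltol-type pyranones), and this rejoins the route at 8.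

**Step 2.** Electrophilic bromination of the anisole ring by any excess bromine, and incomplete acetal exchange that leaves open-chain or 6-hydroxy material, are the likely faults. The fallback uses a halogen-free oxidant and a separate glycosidation. It sets out from 4, which undergoes Achmatowicz rearrangement with mCPBA in CH2Cl2 at 0 °C to 6-hydroxy-2-(3-methoxyphenyl)-2H-pyran-3(6H)-one F8. The hemiacetal is converted into the methyl acetal with HC(OMe)3 and BF3·OEt2 (cat.) in CH2Cl2, which rejoins the route at 6.

## Further compounds

F1 | step 7 | 4-hydroxy-2,3-dimethoxy-4-[5-methoxy-6-(3-methoxyphenyl)-4-oxo-4H-pyran-2-yl]cyclobut-2-en-1-one (racemic) | COc1cccc(c1)-c1oc(cc(=O)c1OC)C1(O)C(OC)=C(OC)C1=O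
F2 | step 7 | 5,8-dihydroxy-3,6,7-trimethoxy-2-(3-methoxyphenyl)-4H-chromen-4-one | COc1cccc(c1)-c1oc2c(O)c(OC)c(OC)c(O)c2c(=O)c1OC
F3 | step 6 | [5-methoxy-6-(3-methoxyphenyl)-4-oxo-4H-pyran-2-yl]zinc chloride | COc1cccc(c1)-c1oc([Zn]Cl)cc(=O)c1OC
F4 | step 6 | 6-iodo-3-methoxy-2-(3-methoxyphenyl)-4H-pyran-4-one | COc1cccc(c1)-c1oc(I)cc(=O)c1OC
F5 | step 6 | [5-methoxy-6-(3-methoxyphenyl)-4-oxo-4H-pyran-2-yl]magnesium chloride | COc1cccc(c1)-c1oc([Mg]Cl)cc(=O)c1OC
F6 | step 3 | (3-bromofuran-2-yl)(3-methoxyphenyl)methanol (racemic) | COc1cccc(c1)C(O)c1occc1Br
F7 | step 3 | 4-bromo-6-hydroxy-2-(3-methoxyphenyl)-2H-pyran-3(6H)-one (diastereomer mixture) | COc1cccc(c1)C1OC(O)C=C(Br)C1=O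
F8 | step 2 | 6-hydroxy-2-(3-methoxyphenyl)-2H-pyran-3(6H)-one (diastereomer mixture) | COc1cccc(c1)C1OC(O)C=CC1=O
A1 | alternative 1 | 5,6,7,8-tetramethoxy-2-(3-methoxyphenyl)chromen-4-one | COc1cccc(c1)-c1cc(=O)c2c(OC)c(OC)c(OC)c(OC)c2o1
A2 | alternative 1 | 3,4,5,6-tetramethoxy-2-(trimethylsilyl)phenyl trifluoromethanesulfonate | COc1c(OC)c(OC)c([Si](C)(C)C)c(OS(=O)(=O)C(F)(F)F)c1OC
A3 | alternative 1 | 3-(3-methoxyphenyl)prop-2-ynoic acid | COc1cccc(c1)C#CC(O)=O
A4 | alternative 1 | 3,4,5,6-tetramethoxybenzyne | COC1=C(OC)C(OC)=C(OC)C#C1
A5 | alternative 2 | 5-hydroxy-3,8-dimethoxy-2-(3-methoxyphenyl)-6,7-bis(4,4,5,5-tetramethyl-1,3,2-dioxaborolan-2-yl)chromen-4-one | COc1cccc(c1)-c1oc2c(OC)c(B3OC(C)(C)C(C)(C)O3)c(B3OC(C)(C)C(C)(C)O3)c(O)c2c(=O)c1OC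
A6 | alternative 2 | pentacarbonyl{methoxy[5-methoxy-6-(3-methoxyphenyl)-4-oxo-4H-pyran-2-yl]methylidene}chromium | COC(=[Cr])c1cc(=O)c(OC)c(o1)-c1cccc(OC)c1.[C-]#[O+].[C-]#[O+].[C-]#[O+].[C-]#[O+].[C-]#[O+]
A7 | alternative 2 | 1,2-bis(4,4,5,5-tetramethyl-1,3,2-dioxaborolan-2-yl)ethyne | CC1(C)OB(OC1(C)C)C#CB1OC(C)(C)C(C)(C)O1
A8 | alternative 3 | 3,5,6,7,8-pentamethoxy-2-(3-methoxyphenyl)chromen-4-one | COc1cccc(c1)-c1oc2c(OC)c(OC)c(OC)c(OC)c2c(=O)c1OC
A9 | alternative 3 | 2-methoxy-1-(3-methoxyphenyl)-3-(2,3,4,5-tetramethoxyphenyl)propane-1,3-dione | COc1cccc(c1)C(=O)C(OC)C(=O)c1cc(OC)c(OC)c(OC)c1OC
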